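The flavone is cut across ring C at C4–C4a and O1–C2. This exposes the hidden symmetry of ring A. A plane through C4a and C7 pairs C5–OH with C8a–O1 and C6–OMe with C8–OMe. The A-ring partner, 2,4-dimethoxybenzene-1,3,5-triol, therefore has a single C–H between two equivalent hydroxyls and offers no regiochemical choice. The other partner is a methyl 2-methoxy-3-aryl-3-oxopropanoate that already carries C2, C3 (with its methoxy group), C4 and ring B as the 4'-benzyl ether. One neutral thermal condensation makes both bonds and closes the 4-pyrone. Hydrogenolysis of one benzyl ether then ends the synthesis.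

Key step: step 7

Remarks on the chemistry
- The target has no stereocentre, no stereogenic axis and no configurable double bond. It is achiral, so no enantioselective step is needed.
- Free phloroglucinol is not benzylated directly, because its ambident anion C-alkylates. The commercial triacetate is used instead.
- The A-ring triol is prone to oxidation. It is released last, by neutral hydrogenolysis, and goes into the key step without storage. The keto ester is therefore made first.

Step 1
Reactants: 1 4-(benzyloxy)benzoic acid
Product: 2 4-(benzyloxy)benzoyl chloride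
Conditions: (COCl)2 (1.3 equiv), DMF (cat.), CH2Cl2, 0 °C → rt; evaporated, used crude
Reagents that add atoms: oxalyl chloride, O=C(Cl)C(=O)Cl
Why: DMF-catalysed (Vilsmeier-type) conversion of a carboxylic acid into its chloride, to which the aryl benzyl ether is inert.

Step 2
Reactants: 2 4-(benzyloxy)benzoyl chloride; 3 methyl methoxyacetate
Product: 5 methyl 3-[4-(benzyloxy)phenyl]-2-methoxy-3-oxopropanoate (racemic), via lithium enolate 4 (not isolated)
Conditions: 3 (2.2 equiv), LiHMDS (2.2 equiv), THF, −78 °C; then 2 (1 equiv) in THF, −78 → −30 °C; aq. NH4Cl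
Reagents that add atoms: LiHMDS, [Li+].C[Si](C)(C)[N-][Si](C)(C)C (supplies only the lithium of 4; no atom of it remains in 5)
Why: Crossed Claisen-type C-acylation of a preformed ester lithium enolate by a non-enolisable aroyl chloride, in which the second equivalent of enolate deprotonates the more acidic β-keto ester as it forms and shields it from a second acylation; the new centre forms racemic, is enolisable and later becomes sp2 C3.

Step 3
Reactants: 6 benzene-1,3,5-triyl triacetate
Product: 7 1,3,5-tris(benzyloxy)benzene
Conditions: BnCl (3.6 equiv), NaH (7 equiv), DMF, 0 °C; H2O (3 equiv) added dropwise, 0 °C → rt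
Reagents that add atoms: benzyl chloride, ClCc1ccccc1
Why: Williamson etherification run as an in-situ deacetylation–benzylation, in which slowly generated hydroxide frees the phenoxides gradually in the presence of excess benzyl chloride and so suppresses C-benzylation.

Step 4
Reactants: 7 1,3,5-tris(benzyloxy)benzene
Product: 8 1,3,5-tris(benzyloxy)-2,4-dibromobenzene
Conditions: NBS (2.05 equiv), CH2Cl2, −20 → 0 °C, dark
Reagents that add atoms: N-bromosuccinimide, O=C1CCC(=O)N1Br
Why: Electrophilic aromatic bromination of a phloroglucinol triether whose three ring C–H are equivalent; each bromine lowers the reactivity of the ring, so two equivalents should stop at the dibromide, and exclusion of light spares the benzylic C–H bonds.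

Step 5
Reactants: 8 1,3,5-tris(benzyloxy)-2,4-dibromobenzene
Product: 9 1,3,5-tris(benzyloxy)-2,4-dimethoxybenzene
Conditions: NaOMe (30% in MeOH, 10 equiv), CuI (0.4 equiv), DMF, 110 °C, Ar
Reagents that add atoms: sodium methoxide, C[O-].[Na+]
Why: Ullmann-type copper(I)-catalysed methoxylation of aryl bromides, a reaction class established for bromides flanked by two alkoxy groups on phloroglucinol-derived rings and compatible with aryl benzyl ethers.

Step 6
Reactants: 9 1,3,5-tris(benzyloxy)-2,4-dimethoxybenzene
Product: 10 2,4-dimethoxybenzene-1,3,5-triol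
Conditions: H2 (1 atm), 10% Pd/C, degassed EtOAc–MeOH, rt; filtered and concentrated under Ar, used at once
Reagents that add atoms: none
Why: Catalytic hydrogenolysis of aryl benzyl ethers, which is neutral, leaves the methyl ethers untouched and needs no aqueous work-up of the oxidation-prone phenol.

Step 7
Reactants: 10 2,4-dimethoxybenzene-1,3,5-triol; 5 methyl 3-[4-(benzyloxy)phenyl]-2-methoxy-3-oxopropanoate (racemic)
Product: 14 4'-benzyloxy-5,7-dihydroxy-3,6,8-trimethoxyflavone, via aroyl(methoxy)ketene 11 (not isolated), via C-acylated diketone 12 (not isolated), via 2-hydroxyflavanone hemiketal 13 (not isolated)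
Conditions: 5 (2 equiv), Ph2O (ca. 1 M), slow Ar sweep, 240 °C, MeOH and H2O distilled out
Reagents that add atoms: none
Why: On heating, the enol form of 5 expels methanol to give ketene 11, which acylates 10 at its only ring C–H (the future C4a), directly or through a reversibly formed aryl ester and acyl shift, and so makes C4–C4a in diketone 12. Ring C then closes by 6-exo-trig addition of one flanking hydroxyl to the aroyl carbonyl (O1–C2, hemiketal 13), and loss of water gives the aromatic 4-pyrone with the C3 methoxy group in place. The closest known reaction type is the Mentzer thermal pyrone synthesis, the acid-free relative of the Simonis chromone condensation, which is established for phloroglucinol-type phenols and aroylacetates, α-substituted ones included. No stereocentre is created in 14, since the labile centre of 5 and those of 12 and 13 all end as the sp2 carbons C2 and C3. The step needs chromone rather than coumarin formation, which the absence of acid secures because Pechmann-type attack of the arene on the aryl-conjugated ketone is not activated whereas the ketene carbon is; site selectivity is secured by the mirror plane of 10 through its C3 and C6, which makes the two flanking hydroxyls identical and renders even a Wessely–Moser ring opening and reclosure degenerate, while acylation of the central hydroxyl is reversible and cannot cyclise. The excess of 5 and the gas sweep, which carries off methanol and water, compensate for loss of ketene by hydration and decarboxylation.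

Step 8
Reactants: 14 4'-benzyloxy-5,7-dihydroxy-3,6,8-trimethoxyflavone
Product: 15 5,7,4'-trihydroxy-3,6,8-trimethoxyflavone (target)
Conditions: H2 (1 atm), 10% Pd/C, THF–MeOH, rt
Reagents that add atoms: none
Why: Catalytic hydrogenolysis of the single aryl benzyl ether; the tetrasubstituted C2=C3 bond of the aromatic 4-pyrone and the methyl ethers should not react at 1 atm and room temperature.

Compound list
1 | 4-(benzyloxy)benzoic acid | O=C(O)c1ccc(OCc2ccccc2)cc1 | starting material
2 | 4-(benzyloxy)benzoyl chloride | O=C(Cl)c1ccc(OCc2ccccc2)cc1 | intermediate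
3 | methyl methoxyacetate | COCC(=O)OC | starting material
4 | lithium enolate of methyl methoxyacetate (not isolated; drawn in the chelated geometry with the enolate oxygen cis to the α-methoxy group; the geometry has no consequence) | [Li+].CO/C=C(\[O-])OC | intermediate
5 | methyl 3-[4-(benzyloxy)phenyl]-2-methoxy-3-oxopropanoate (racemic, enolisable centre) | COC(=O)C(OC)C(=O)c1ccc(OCc2ccccc2)cc1 | intermediate
6 | benzene-1,3,5-triyl triacetate (phloroglucinol triacetate) | CC(=O)Oc1cc(OC(C)=O)cc(OC(C)=O)c1 | starting material
7 | 1,3,5-tris(benzyloxy)benzene | c1ccc(COc2cc(OCc3ccccc3)cc(OCc3ccccc3)c2)cc1 | intermediate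
8 | 1,3,5-tris(benzyloxy)-2,4-dibromobenzene | Brc1c(OCc2ccccc2)cc(OCc2ccccc2)c(Br)c1OCc1ccccc1 | intermediate
9 | 1,3,5-tris(benzyloxy)-2,4-dimethoxybenzene | COc1c(OCc2ccccc2)cc(OCc2ccccc2)c(OC)c1OCc1ccccc1 | intermediate
10 | 2,4-dimethoxybenzene-1,3,5-triol | Oc1cc(O)c(OC)c(O)c1OC | intermediate
11 | 3-[4-(benzyloxy)phenyl]-2-methoxy-3-oxoprop-1-en-1-one, the aroyl(methoxy)ketene (not isolated) | COC(=C=O)C(=O)c1ccc(OCc2ccccc2)cc1 | intermediate
12 | 1-[4-(benzyloxy)phenyl]-2-methoxy-3-(2,4,6-trihydroxy-3,5-dimethoxyphenyl)propane-1,3-dione (not isolated; racemic, labile centre) | COC(C(=O)c1ccc(OCc2ccccc2)cc1)C(=O)c1c(O)c(OC)c(O)c(OC)c1O | intermediate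
13 | 2-[4-(benzyloxy)phenyl]-2,5,7-trihydroxy-3,6,8-trimethoxychroman-4-one (not isolated; mixture of racemic diastereomers) | COC1C(=O)c2c(O)c(OC)c(O)c(OC)c2OC1(O)c1ccc(OCc2ccccc2)cc1 | intermediate
14 | 2-[4-(benzyloxy)phenyl]-5,7-dihydroxy-3,6,8-trimethoxy-4H-chromen-4-one (4'-benzyloxy-5,7-dihydroxy-3,6,8-trimethoxyflavone) | COc1c(O)c(OC)c2oc(-c3ccc(OCc4ccccc4)cc3)c(OC)c(=O)c2c1O | intermediate
15 | 5,7-dihydroxy-2-(4-hydroxyphenyl)-3,6,8-trimethoxy-4H-chromen-4-one (achiral) | COc1c(O)c(OC)c2oc(-c3ccc(O)cc3)c(OC)c(=O)c2c1O | target

Total step count: 8. Longest linear sequence: 6 (steps 3, 4, 5, 6, 7, 8).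

Steps most likely to fail

Step 7. The electron-rich triol may break down oxidatively or thermally before it is C-acylated. The ketene may be drained by hydration and decarboxylation, or the reaction may leak into the coumarin manifold. The fallback sets out from 10 and returns at 14, and it builds ring C in stages at lower temperature.
- Hoesch acylation of 10 with methoxyacetonitrile (ZnCl2, dry HCl, Et2O, 0 °C) should precipitate 2-methoxy-1-(2,4,6-trihydroxy-3,5-dimethoxyphenyl)ethan-1-iminium chloride F1.
- Boiling water hydrolyses this salt to 2-methoxy-1-(2,4,6-trihydroxy-3,5-dimethoxyphenyl)ethan-1-one F2.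
- 4-(Benzyloxy)benzoic anhydride F3 is made from 1 and 2 (Et3N, CH2Cl2).
- An Allan–Robinson condensation of F2 with excess F3 and Et3N at 160–170 °C should give 2-[4-(benzyloxy)phenyl]-3,6,8-trimethoxy-4-oxo-4H-chromene-5,7-diyl bis[4-(benzyloxy)benzoate] F4.
- KOH in aqueous methanol, followed by acidification, removes the two aryl esters and delivers 14.

Step 5. Hydrodebromination may compete with C–O coupling at the doubly flanked positions. The reaction may also stall after the first substitution, or hot methoxide may slowly cleave a benzyl ether. The fallback sets out from 8 and returns at 9. It makes the two C–O bonds one at a time by oxidation of aryl–boron bonds and O-methylation.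
- Bromine–lithium exchange on 8 (n-BuLi, 1.05 equiv, THF, −78 °C) gives [2,4,6-tris(benzyloxy)-3-bromophenyl]lithium F5.
- B(OMe)3 converts it into lithium [2,4,6-tris(benzyloxy)-3-bromophenyl]trimethoxyborate F6.
- H2O2/NaOH in the same flask gives 2,4,6-tris(benzyloxy)-3-bromophenol F7.
- MeI/K2CO3 in acetone gives 1,3,5-tris(benzyloxy)-2-bromo-4-methoxybenzene F8.
- The same operations on F8 lead through [2,4,6-tris(benzyloxy)-3-methoxyphenyl]lithium F9 and lithium [2,4,6-tris(benzyloxy)-3-methoxyphenyl]trimethoxyborate F10 to 2,4,6-tris(benzyloxy)-3-methoxyphenol F11.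
- Methylation of F11 (MeI/K2CO3) gives 9.

Step 2. O-acylation of the enolate, further acylation of the product enolate or self-condensation of the methoxyacetate may erode the C-acylation. The fallback sets out from 3 (as its enolate 4) and returns at 5. It replaces acylation by addition and oxidation.
- Aldol addition of 4 to purchased 4-(benzyloxy)benzaldehyde F12 (THF, −78 °C) gives methyl 3-[4-(benzyloxy)phenyl]-3-hydroxy-2-methoxypropanoate F13 as a mixture of racemic diastereomers.
- The composition of that mixture does not matter, because Dess–Martin periodinane (CH2Cl2, rt) oxidises the benzylic carbinol to 5.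

Further compounds
F1 | step 7 | 2-methoxy-1-(2,4,6-trihydroxy-3,5-dimethoxyphenyl)ethan-1-iminium chloride | COCC(=[NH2+])c1c(O)c(OC)c(O)c(OC)c1O.[Cl-]
F2 | step 7 | 2-methoxy-1-(2,4,6-trihydroxy-3,5-dimethoxyphenyl)ethan-1-one | COCC(=O)c1c(O)c(OC)c(O)c(OC)c1O
F3 | step 7 | 4-(benzyloxy)benzoic anhydride | O=C(OC(=O)c1ccc(OCc2ccccc2)cc1)c1ccc(OCc2ccccc2)cc1
F4 | step 7 | 2-[4-(benzyloxy)phenyl]-3,6,8-trimethoxy-4-oxo-4H-chromene-5,7-diyl bis[4-(benzyloxy)benzoate] | COc1c(OC(=O)c2ccc(OCc3ccccc3)cc2)c(OC)c2oc(-c3ccc(OCc4ccccc4)cc3)c(OC)c(=O)c2c1OC(=O)c1ccc(OCc2ccccc2)cc1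
F5 | step 5 | [2,4,6-tris(benzyloxy)-3-bromophenyl]lithium | [Li]c1c(OCc2ccccc2)cc(OCc2ccccc2)c(Br)c1OCc1ccccc1
F6 | step 5 | lithium [2,4,6-tris(benzyloxy)-3-bromophenyl]trimethoxyborate | [Li+].CO[B-](OC)(OC)c1c(OCc2ccccc2)cc(OCc2ccccc2)c(Br)c1OCc1ccccc1
F7 | step 5 | 2,4,6-tris(benzyloxy)-3-bromophenol | Oc1c(OCc2ccccc2)cc(OCc2ccccc2)c(Br)c1OCc1ccccc1
F8 | step 5 | 1,3,5-tris(benzyloxy)-2-bromo-4-methoxybenzene | COc1c(OCc2ccccc2)cc(OCc2ccccc2)c(Br)c1OCc1ccccc1
F9 | step 5 | [2,4,6-tris(benzyloxy)-3-methoxyphenyl]lithium | [Li]c1c(OCc2ccccc2)cc(OCc2ccccc2)c(OC)c1OCc1ccccc1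
F10 | step 5 | lithium [2,4,6-tris(benzyloxy)-3-methoxyphenyl]trimethoxyborate | [Li+].CO[B-](OC)(OC)c1c(OCc2ccccc2)cc(OCc2ccccc2)c(OC)c1OCc1ccccc1
F11 | step 5 | 2,4,6-tris(benzyloxy)-3-methoxyphenol | Oc1c(OCc2ccccc2)cc(OCc2ccccc2)c(OC)c1OCc1ccccc1
F12 | step 2 | 4-(benzyloxy)benzaldehyde (purchased) | O=Cc1ccc(OCc2ccccc2)cc1
F13 | step 2 | methyl 3-[4-(benzyloxy)phenyl]-3-hydroxy-2-methoxypropanoate (mixture of racemic diastereomers) | COC(=O)C(OC)C(O)c1ccc(OCc2ccccc2)cc1
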